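I decided to count turnovers first, meaning product made per catalyst charged, and to hold that count against what the earlier runs reached.

| setting | spring | midnight | summer | flask |
|---|---|---|---|---|
| substrate | 0.10 M | 0.10 M | 0.10 M | 0.10 M |
| partner | 0.35 equiv | 1.4 equiv | 0.70 equiv | 0.700 equiv |
| free catalyst | 0.5 mol% | 0.5 mol% | 1 mol% | 0.5 mol% |
| remark | run made earlier | run made earlier | run made earlier |  |

- spring (time / h: product / %): 1.50: 7; 3.00: 14; 5.00: 17; 6.00: 15; 8.00: 21; 10.0: 19
- midnight (time / h: product / %): 0.833: 17; 1.33: 18; 2.00: 23; 4.00: 35; 6.00: 40; 10.0: 38
- summer (time / h: product / %): 2.00: 27; 4.00: 35; 6.00: 37; 8.00: 38; 10.0: 36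

(scatter of a reading: 2 percentage points)

- apparent order in free catalyst when 20% of the substrate are converted (percent change of the rate of making product for one percent more free catalyst charged)
- factor on the rate of making product when 20% of the substrate are converted if free catalyst is charged twice over



The midnight run levelled at a reading of 78.0 turnovers, and I took that as a ceiling. In the flask, 20% conversion on 0.5 mol% of catalyst means 40.0 turnovers, so the used share of the ceiling is 51.3%. For the opposite outcome, a rate simply proportional to catalyst with an order of 1 and a factor of 2, this share would have to lie near zero. The flask stood at about half. I let the rate go with the catalyst charged times the share of the ceiling still unused, which gave an order of 2.05. Doubled catalyst would reach the same conversion at 20.0 turnovers, which gave a factor of 3.05.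

The forecast came to the same figures, 2.05 and 3.05, saying “the catalyst must be dying”. The flask gave an order of 2.2 and a factor of 3.45.

    catalyst intermediate C ⇌ free catalyst + product (K = 0.0250 M, k = 1100 h⁻¹)
    substrate + catalyst intermediate A ⇌ catalyst intermediate B (K = 24.0 M⁻¹, k = 2.00 × 10⁵ M⁻¹ h⁻¹)
    partner + free catalyst → catalyst intermediate A (k = 600 M⁻¹ h⁻¹)
    catalyst intermediate B → catalyst intermediate C (k = 30000 h⁻¹)
    2 partner → homo dimer (k = 4.40 M⁻¹ h⁻¹)

The line to watch in the flask was partner, the limiting reagent here: it stood at 57.1% of its charge after 0.800 h, while half of the turnover of the step from partner and free catalyst up to 8.00 h was done by 1.31 h, and at the start the step to homo dimer used partner about twice as fast as that step. By 80.0 h the flask held 0% partner, with free catalyst at 44.1% and catalyst intermediate C at 55.9%, and it had made 63.5 turnovers, fewer than the ceiling. The summer run read 38.0 turnovers at 8.00 h, about half of the ceiling.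

Readings and results come from a simulation with made-up constants, and the scatter is random.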